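## Structural features

δ-Viniferin is a resveratrol dehydrodimer built on a 2,3-dihydrobenzofuran. Benzo ring A (C3a to C7a) is fused to a dihydrofuran whose O1 sits on C7a; C2 carries the 4-hydroxyphenyl ring B, C3 the 3,5-dihydroxyphenyl ring C, and C5 (para to O1) an (E)-3,5-dihydroxystyryl arm (ring D). C2 and C3 are adjacent stereocentres, both S, with rings B and C trans. C2 is a benzylic ether carbon and C3 a doubly benzylic methine, and no other functional handle stands near them.

The fragile points are four. The O1–C2 benzylic aryl ether ionises under acid because ring B has a para oxygen. The C3–H bond, if removed by base, can expel O1 and open the ring. The E-stilbene is sensitive to light, acid and cations. The five phenols are oxidisable.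

The real difficulty is to set absolute and relative configuration at two contiguous methines that carry only aryl groups, and then to free five phenols without ionising C2 or attacking the alkene. Only C3 is configurationally robust, because C2 re-closes to the trans ring whenever it ionises; C3 is therefore the centre that must be set with certainty. The key step treats C2–C3 as the former double bond of an (E)-alkenyl boronate: ring C is already on C3, ring B enters at C2 from boron, C3a of ring A enters at C3 from palladium, and the boron left on C2 holds the place of O1.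

## Logic of the disconnections

19 ⇒ 18. The five O–CH3 bonds are made free last. Methyl is chosen because every building block is then commercial and inert to organolithium, palladium, perborate, alkoxide and hydride. Nothing is gained in skeleton, but the route stays short. The forward dealkylation must not destroy O1–C2 or the alkene; it is tolerable because C2, if it ionises, can only re-close under the control of C3 to the trans ring.

18 ⇒ 16 + 17. The C=C bond of the C5 arm is cut. This removes ring D and the only alkene in one convergent step, and 17 is commercial. The forward olefination must be E-selective and must not deprotonate C3.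

16 ⇒ 15 ⇒ 14. No skeletal bond is cut; the C5 carbon is taken back from aldehyde through alcohol to methyl ester. An ester, not an aldehyde, has to stand para to C7a in the earlier steps, because it activates the ring for closure and survives peroxide. Hydride and oxidant must leave the heterocycle alone.

14 ⇒ 13. O1–C7a is cut. Closing this bond by displacement of a fluoride on ring A (ortho to C3a, para to the ester) leaves the C2–O bond untouched, so the configuration at C2 is carried, and 13 is acyclic. The five-membered closure must outrun fragmentation of the alkoxide and epimerisation at C3.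

13 ⇒ 12. The C2–O bond is exchanged for a C2–B bond. Carbon–boron bonds are oxidised with retention, so O1 inherits the configuration that boron had. The oxidant must spare the ester and the activated C–F bond.

12 ⇒ 11 + 8, and 11 ⇒ 6 + 10. C2–ring B and C3–C3a are cut together. Both stereocentres then arise in one catalytic event from three achiral pieces, and anti addition across an E-alkene gives the relative configuration that becomes trans. The forward step demands that the metallate shift beat direct boron-to-palladium transfer. A pinacol ester on boron is the obvious choice, but with a β-substituent it is prone to direct transfer; boron therefore carries the rigid diolate of 2. Palladium must stay cationic, so the electrophile is a triflate and the bromide that accompanies 10 is precipitated. 8 carries fluorine ortho to the reacting carbon and the ester para to fluorine as spectators for the later steps.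

6 ⇒ 3 + 4 + 2, and 2 ⇒ 1. The alkenyl C–B bond is cut by hydroboration of 3 with 4, and the B–O bonds by ester exchange with 2; the E geometry must be secured. The two C–CH3 bonds of 2 go back to the carbonyl carbons of 1; the cis diol is required.

10 ⇒ 9 and 8 ⇒ 7. A C–Li bond is traced to C–Br and the O–S bond of the triflate to the phenol. Both are routine; the only constraint is that no free aryllithium may remain when 8 is added.

## Other disconnections considered

Alternative 1: The cut goes through ring A itself: C3a–C7a, C4–C5 and C6–C7 are broken. This leaves the silyl-capped ynol ether diyne A2 (it already holds O1, C2, C3 and rings B and C) and the conjugated enyne A3 (C5, C6 and the complete arm). In the forward sense Cp*RuCl(cod) would join the two alkynes of A2 to a ruthenacyclopentadiene and insert the alkyne of A3, closing benzo ring A and the dihydrofuran in one neutral step to A1; ipso-protodesilylation at C7 would then give 18.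
- In its favour: three C–C bonds and two rings form in one operation, the E-alkene arrives ready-made, and the silyl group should steer the arm to C5 (meta to silicon). No SNAr, redox adjustment or olefination is needed afterwards. On bonds and rings formed per step, and on the number of steps after the key step, this alternative is the better one.
- Against it: the step creates no stereocentre, so the whole C2/C3 problem moves into the synthesis of A2, for which a separate asymmetric route would have to be devised. C3–H of A2 is both benzylic and propargylic and would meet the strong base needed to make an ynol ether. Silyl ynol ethers are sensitive to moisture and acid, and A3 can react through its alkene or trimerise with itself.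
- Comparison: it is more convergent at the ring level but less so at the stereochemical level. It carries stereochemistry where the chosen key step creates it. The total step count would most probably be higher because of A2, and the final demethylation is the same.

Alternative 2: Ring A is removed as an aryne: O1–C7a and C3–C3a are cut, which leads back to the trans epoxide A5 and the ortho-silylaryl triflate A6. Forward, CsF would release the aryne from A6. The epoxide oxygen would add to C7a, the position remote from the C4 chlorine, as expected for a 3-haloaryne. The aryl anion at C3a would then collapse onto the benzylic carbon bearing ring C while its C–O bond opens, giving A4.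
- In its favour: the absolute configuration would come from an enantioselective epoxidation of an E-alkene, a mature reaction, so on the source of chirality this alternative is at least the equal of the chosen plan. Both ring bonds form under mild fluoride conditions. Ring B is carried as an aryl triflate, which makes C2 less prone to ionise and is removed by mild hydrolysis; this is better than a methyl ether on that ring. The C5 bromide would allow the arm to be attached in one coupling step, for example with 6, which is shorter than the three steps from 14 to 18.
- Against it: C3–C3a must form with retention at C3 through a front-side, cation-like collapse at a carbon whose 3,5-dimethoxyphenyl ring stabilises positive charge poorly. Leakage to the cis isomer, hydride or aryl shift to carbonyl compounds, and plain epoxide opening by fluoride are all conceivable. Aryne insertion into an epoxide C–O bond has a narrow precedent base. The chlorine that secures the regiochemistry must later be removed in the presence of either the C5 bromide or the stilbene. A6 needs a multi-step preparation, and four methyl ethers remain.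
- Comparison: the ring and two ring bonds form in one step (better on structure). The stereochemical relay depends on the lifetime of an ion pair instead of a stereospecific anti addition (weaker on mechanism). The overall length is expected to be similar once A6, dechlorination and triflate cleavage are counted.

Alternative 3: C2–C3 and O1–C2 are cut, so that C2 with ring B comes from the chiral benzylic sulfonium salt A9, and ring A, O1, C3 and ring C come from the sulfone A8. Forward, Cs2CO3 would eliminate sulfinate from A8 to an ortho-quinone methide and deprotonate A9 to the ylide. Conjugate addition of the ylide carbon to the exocyclic carbon (C2–C3), followed by displacement of the thiolane by the phenoxide (O1–C2), would give A7.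
- In its favour: it is a metal-free, one-step ring construction. The trans arrangement follows from the anti betaine and the SN2 closure, which makes it the equal of the chosen plan on relative configuration. Both components are reachable in very few steps, and the C5 bromide could be coupled with 6 to reach 18 directly. On step economy this is the best of the four plans.
- Against it: absolute control rests on a stoichiometric chiral sulfide, and the centre that matters most, C3, is formed at the quinone methide carbon, two bonds away from sulfur. If the conjugate addition is reversible, the enantiomeric outcome is decided in the ring closure and is hard to predict for this quinone methide. A9 would be used as a single antipode; the one that leads to (2S,3S) would have to be established. The chiral thiolane has to be prepared and recovered.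
- Comparison: the three-component logic around C2–C3 is similar and relative control is equal. Absolute control comes from a catalyst-bound alkene face and a stereospecific shift in the chosen plan, against a remote auxiliary in the alternative. The alternative has fewer steps, and the final demethylation is the same.

Key step: step 4

Assumption: the (Rp,Rp) antipode of the MandyPhos ligand is taken to bind the alkene face that leads to (1S,2S)-12; if the sense of induction is the opposite, the (Sp,Sp) antipode is used and nothing else changes.

## Route

Step 1
Reactants: 1 acenaphthylene-1,2-dione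
Product: 2 (1R,2S)-1,2-dimethyl-1,2-dihydroacenaphthylene-1,2-diol (cis diol, meso)
Conditions: AlMe3 (4 equiv), toluene, 0 °C → rt; aq. potassium sodium tartrate; recrystallisation
Reagents that add atoms: trimethylaluminium, C[Al](C)C
Why: Two successive 1,2-additions of methyl to the 1,2-diketone; the second methyl should enter anti to the bulky aluminium alkoxide formed first, which places both oxygens on the same face, and crystallisation should remove any trans isomer.

Step 2
Reactants: 3 1-ethynyl-3,5-dimethoxybenzene; 4 catecholborane; 2 cis diol
Product: 6 (E)-2-(3,5-dimethoxyphenyl)ethenylboronic ester of diol 2 [alkenyl B(mac)], via catechol ester of the (E)-alkenylboronic acid 5 (not isolated)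
Conditions: 4 (1.1 equiv), (c-C6H11)2BH (5 mol %), THF, rt; then 2 (1.0 equiv), rt
Reagents that add atoms: none
Why: Syn, anti-Markovnikov alkyne hydroboration fixes the E geometry with boron on the terminal carbon, and the aliphatic cis diol 2 then displaces catechol by boronic ester exchange to give an ester that should survive chromatography. The diolate of 2 replaces pinacol because β-substituted alkenyl pinacol borates tend to undergo direct boron-to-palladium transfer in step 4.

Step 3
Reactants: 7 methyl 4-fluoro-3-hydroxybenzoate
Product: 8 methyl 4-fluoro-3-(trifluoromethylsulfonyloxy)benzoate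
Conditions: Tf2O (1.2 equiv), pyridine, CH2Cl2, 0 °C
Reagents that add atoms: trifluoromethanesulfonic anhydride, O=S(=O)(OS(=O)(=O)C(F)(F)F)C(F)(F)F
Why: O-Sulfonylation of a phenol; the triflate is the halide-free electrophile that step 4 requires, and fluorine and ester are not affected.

Step 4
Reactants: 9 4-bromoanisole; 6 alkenyl B(mac); 8 methyl 4-fluoro-3-(trifluoromethylsulfonyloxy)benzoate
Product: 12 methyl 3-[(1S,2S)-1-(3,5-dimethoxyphenyl)-2-(4-methoxyphenyl)-2-B(mac)-ethyl]-4-fluorobenzoate, via 4-methoxyphenyllithium 10 (not isolated), via lithium alkenyl(aryl)borate 11 (not isolated)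
Conditions: 9, t-BuLi (2.0 equiv), THF, −78 °C; 6 (1.05 equiv), −78 °C → rt; then 8 (1.0 equiv), Pd(OAc)2 (2 mol %), (Rp,Rp)-MandyPhos Fe[C5H3(PAr2)(CH(NMe2)Ph)]2 (Ar = 3,5-Me2C6H3, 2.4 mol %), KOTf (2 equiv), THF, 60 °C
Reagents that add atoms: none
Why: Oxidative addition of 8 to zerovalent palladium (formed in the flask from Pd(OAc)2 and the bisphosphine) should give a cationic divalent arylpalladium triflate that binds the alkene of borate 11 instead of transmetalating. π-Activation triggers a 1,2-shift of the 4-methoxyphenyl group from boron to C2 anti to palladium while the Pd–C3 bond forms, and reductive elimination then joins C3 to C3a with retention and returns zerovalent palladium. The closest known reaction type is the enantioselective conjunctive cross-coupling of β-substituted alkenylboron ate complexes with aryl triflates, for which hindered diolates such as that of 2 are the boron ligands of choice. No ring is closed in this step. C3 is controlled by the chiral bisphosphine, which selects the alkene face bound by palladium; C2 follows from C3 through the stereospecific anti shift across the E-alkene, so the anti (1S,2S) adduct should result, and this maps onto the trans ring. The step needs the metallate shift to win over direct boron-to-palladium transfer; this is secured by the rigid diolate on boron and by keeping palladium cationic (triflate electrophile, KOTf to precipitate the bromide from the lithium exchange as KBr). It also needs chemoselectivity for C–OTf over C–F and the ester; this is secured because 6 is in slight excess so that no free aryllithium remains, and because aryl fluorides do not add to palladium under these conditions.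

Step 5
Reactants: 12 conjunctive coupling product
Product: 13 methyl 3-[(1S,2S)-1-(3,5-dimethoxyphenyl)-2-hydroxy-2-(4-methoxyphenyl)ethyl]-4-fluorobenzoate
Conditions: NaBO3·4H2O (5 equiv), THF/H2O (1:1), rt
Reagents that add atoms: sodium perborate tetrahydrate, [Na+].[O-]OB=O.O.O.O.O
Why: Boronate oxidation: the peroxo adduct at boron undergoes 1,2-migration of C2 from boron to oxygen with retention, so the C2–O bond takes the place of the C2–B bond. Perborate (about pH 10) is preferred to NaOH/H2O2 to spare the methyl ester and the activated C–F bond, and diol 2 is recovered.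

Step 6
Reactants: 13 fluoro alcohol
Product: 14 methyl (2S,3S)-3-(3,5-dimethoxyphenyl)-2-(4-methoxyphenyl)-2,3-dihydro-1-benzofuran-5-carboxylate
Conditions: KN(SiMe3)2 (1.1 equiv), THF/DMF (4:1), 0 °C → rt
Reagents that add atoms: none
Why: Intramolecular SNAr (addition–elimination, five-membered ring) of the potassium alkoxide at the C–F carbon, whose anionic intermediate is stabilised by the para ester. No bond at C2 or C3 changes, so the anti adduct should close to the trans ring with both centres intact; one equivalent of a non-nucleophilic base at low temperature limits alkoxide fragmentation and deprotonation at C3.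

Step 7
Reactants: 14 dihydrobenzofuran ester
Product: 15 [(2S,3S)-3-(3,5-dimethoxyphenyl)-2-(4-methoxyphenyl)-2,3-dihydro-1-benzofuran-5-yl]methanol
Conditions: i-Bu2AlH (2.5 equiv), CH2Cl2, −78 → 0 °C; aq. potassium sodium tartrate
Reagents that add atoms: none
Why: Hydride reduction of the aryl ester to the benzylic alcohol; full reduction followed by re-oxidation is chosen because a partial reduction of an aryl ester is hard to stop at the aldehyde.

Step 8
Reactants: 15 benzylic alcohol
Product: 16 (2S,3S)-3-(3,5-dimethoxyphenyl)-2-(4-methoxyphenyl)-2,3-dihydro-1-benzofuran-5-carbaldehyde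
Conditions: MnO2 (15 equiv), CH2Cl2, rt
Reagents that add atoms: none
Why: Heterogeneous oxidation of a benzylic alcohol to the aldehyde under neutral conditions; over-oxidation is not expected and neither acid nor base reaches C2 or C3.

Step 9
Reactants: 16 aldehyde; 17 diethyl (3,5-dimethoxybenzyl)phosphonate
Product: 18 (2S,3S)-3-(3,5-dimethoxyphenyl)-5-[(E)-2-(3,5-dimethoxyphenyl)ethenyl]-2-(4-methoxyphenyl)-2,3-dihydro-1-benzofuran
Conditions: 17 (1.3 equiv), KOt-Bu (1.25 equiv), THF, 0 °C; then 16, 0 °C → rt; exclusion of light
Reagents that add atoms: none
Why: Horner–Wadsworth–Emmons olefination: the benzylic phosphonate anion adds reversibly to the aryl aldehyde and eliminates through the more stable anti arrangement, which should give the E-stilbene. The base is kept below the amount of phosphonate so that no free alkoxide is left to deprotonate C3.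

Step 10
Reactants: 18 pentamethyl ether
Product: 19 (2S,3S)-trans-δ-viniferin
Conditions: BBr3 (10 equiv), CH2Cl2, −78 °C → rt, dark; then MeOH, H2O
Reagents that add atoms: none
Why: Lewis acid-mediated cleavage of the five aryl methyl ethers (bromide attacks the methyl group of each boron-bound ether). C3 cannot ionise and holds its configuration, while C2, should it ionise reversibly, is expected to re-close to the more stable trans ring, so no new stereochemical decision is made here.

## Compound list

1 | acenaphthylene-1,2-dione | O=C1C(=O)c2cccc3cccc1c23 | starting material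
2 | (1R,2S)-1,2-dimethyl-1,2-dihydroacenaphthylene-1,2-diol (cis, meso) | C[C@]1(O)c2cccc3cccc(c23)[C@@]1(C)O | intermediate
3 | 1-ethynyl-3,5-dimethoxybenzene | C#Cc1cc(OC)cc(OC)c1 | starting material
4 | catecholborane (1,3,2-benzodioxaborole) | B1Oc2ccccc2O1 | starting material
5 | 2-[(E)-2-(3,5-dimethoxyphenyl)ethenyl]-1,3,2-benzodioxaborole | COc1cc(/C=C/B2Oc3ccccc3O2)cc(OC)c1 | intermediate (not isolated)
6 | (6bR,9aS)-8-[(E)-2-(3,5-dimethoxyphenyl)ethenyl]-6b,9a-dimethyl-6b,9a-dihydroacenaphtho[1,2-d][1,3,2]dioxaborole | COc1cc(/C=C/B2O[C@@]3(C)c4cccc5cccc(c45)[C@@]3(C)O2)cc(OC)c1 | intermediate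
7 | methyl 4-fluoro-3-hydroxybenzoate | COC(=O)c1ccc(F)c(O)c1 | starting material
8 | methyl 4-fluoro-3-(trifluoromethylsulfonyloxy)benzoate | COC(=O)c1ccc(F)c(OS(=O)(=O)C(F)(F)F)c1 | intermediate
9 | 4-bromoanisole | COc1ccc(Br)cc1 | starting material
10 | 4-methoxyphenyllithium | [Li]c1ccc(OC)cc1 | intermediate (not isolated)
11 | lithium [(E)-2-(3,5-dimethoxyphenyl)ethenyl](4-methoxyphenyl)borate of diol 2 (configuration at boron not defined) | [Li+].COc1ccc([B-]2(/C=C/c3cc(OC)cc(OC)c3)O[C@@]3(C)c4cccc5cccc(c45)[C@@]3(C)O2)cc1 | intermediate (not isolated)
12 | methyl 3-[(1S,2S)-1-(3,5-dimethoxyphenyl)-2-(4-methoxyphenyl)-2-[(6bR,9aS)-6b,9a-dimethyl-6b,9a-dihydroacenaphtho[1,2-d][1,3,2]dioxaborol-8-yl]ethyl]-4-fluorobenzoate | COc1ccc([C@@H](B2O[C@@]3(C)c4cccc5cccc(c45)[C@@]3(C)O2)[C@@H](c2cc(OC)cc(OC)c2)c2cc(C(=O)OC)ccc2F)cc1 | intermediate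
13 | methyl 3-[(1S,2S)-1-(3,5-dimethoxyphenyl)-2-hydroxy-2-(4-methoxyphenyl)ethyl]-4-fluorobenzoate | COc1ccc([C@@H](O)[C@@H](c2cc(OC)cc(OC)c2)c2cc(C(=O)OC)ccc2F)cc1 | intermediate
14 | methyl (2S,3S)-3-(3,5-dimethoxyphenyl)-2-(4-methoxyphenyl)-2,3-dihydro-1-benzofuran-5-carboxylate | COc1ccc([C@H]2Oc3ccc(C(=O)OC)cc3[C@@H]2c2cc(OC)cc(OC)c2)cc1 | intermediate
15 | [(2S,3S)-3-(3,5-dimethoxyphenyl)-2-(4-methoxyphenyl)-2,3-dihydro-1-benzofuran-5-yl]methanol | COc1ccc([C@H]2Oc3ccc(CO)cc3[C@@H]2c2cc(OC)cc(OC)c2)cc1 | intermediate
16 | (2S,3S)-3-(3,5-dimethoxyphenyl)-2-(4-methoxyphenyl)-2,3-dihydro-1-benzofuran-5-carbaldehyde | COc1ccc([C@H]2Oc3ccc(C=O)cc3[C@@H]2c2cc(OC)cc(OC)c2)cc1 | intermediate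
17 | diethyl (3,5-dimethoxybenzyl)phosphonate | CCOP(=O)(Cc1cc(OC)cc(OC)c1)OCC | starting material
18 | (2S,3S)-3-(3,5-dimethoxyphenyl)-5-[(E)-2-(3,5-dimethoxyphenyl)ethenyl]-2-(4-methoxyphenyl)-2,3-dihydro-1-benzofuran | COc1ccc([C@H]2Oc3ccc(/C=C/c4cc(OC)cc(OC)c4)cc3[C@@H]2c2cc(OC)cc(OC)c2)cc1 | intermediate
19 | (2S,3S)-trans-δ-viniferin | Oc1ccc([C@H]2Oc3ccc(/C=C/c4cc(O)cc(O)c4)cc3[C@@H]2c2cc(O)cc(O)c2)cc1 | target

## Step count and least certain steps

Total step count: 10 steps. Longest linear sequence: 9 steps (1 → 2 → 6 → 12 → 13 → 14 → 15 → 16 → 18 → 19; 8 steps from 3 if diol 2 is bought).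

Step 4 (key step). The most likely failure is direct transfer of the alkenyl or aryl group from boron to palladium (the Suzuki–Miyaura pathway) in place of the metallate shift. Alkene binding is slowed by the β-aryl group and by the hindered, electron-poor ortho-fluoro arylpalladium. Residual bromide would also block the cationic site, and facial selectivity could erode with this hindered electrophile. The fallback gives up catalytic enantiocontrol; it sets out from 3, 9 and 8 and comes back at 14. Sonogashira coupling of 3 with 9 (PdCl2(PPh3)2, CuI, Et3N, 80 °C) gives 1,3-dimethoxy-5-[(4-methoxyphenyl)ethynyl]benzene F1. Acid-catalysed hydration (CF3SO3H cat., H2O, CF3CH2OH, 60 °C), directed by the para methoxy group, gives 2-(3,5-dimethoxyphenyl)-1-(4-methoxyphenyl)ethan-1-one F2. Palladium-catalysed α-arylation of F2 with 8 (Pd(OAc)2, XPhos, K3PO4, toluene, 100 °C), followed in the same flask by enolate O-SNAr at the C–F carbon (DMF, 120 °C), gives methyl 3-(3,5-dimethoxyphenyl)-2-(4-methoxyphenyl)-1-benzofuran-5-carboxylate F3. Ionic hydrogenation (Et3SiH, CF3CO2H, CH2Cl2), with acid equilibration at C2, gives the racemic trans methyl 3-(3,5-dimethoxyphenyl)-2-(4-methoxyphenyl)-2,3-dihydro-1-benzofuran-5-carboxylate F4. F4 is resolved by preparative chromatography on a chiral stationary phase to give 14.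

Step 10. The most likely failure is ionisation of O1–C2 by the boron halide followed by capture of the benzylic cation by the electron-rich alkene or arene of a second molecule (oligomerisation), together with addition of HBr to the stilbene. The fallback takes the alkene out of the acidic step and ends with a fluoride deprotection; it sets out from 16 and comes back at 19. BBr3 (CH2Cl2, −78 °C → rt) on 16 gives (2S,3S)-3-(3,5-dihydroxyphenyl)-2-(4-hydroxyphenyl)-2,3-dihydro-1-benzofuran-5-carbaldehyde F5. Silylation (t-BuMe2SiCl, imidazole, DMF) gives the tris(tert-butyldimethylsilyl) ether of that aldehyde F6. The partner is made from commercial 3,5-bis(tert-butyldimethylsilyloxy)benzaldehyde: NaBH4 gives [3,5-bis(tert-butyldimethylsilyloxy)phenyl]methanol F7, Appel bromination (CBr4, PPh3) gives 1-(bromomethyl)-3,5-bis(tert-butyldimethylsilyloxy)benzene F8, and Arbuzov reaction with P(OEt)3 (120 °C) gives diethyl [3,5-bis(tert-butyldimethylsilyloxy)benzyl]phosphonate F9. Horner–Wadsworth–Emmons olefination of F6 with F9 (NaH, THF, 0 °C) gives the pentakis(tert-butyldimethylsilyl) ether of (2S,3S)-trans-δ-viniferin F10. Desilylation (n-Bu4NF, AcOH, THF, 0 °C) gives 19.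

Step 9. The most likely failures are deprotonation at C3 by alkoxide or phosphonate anion with expulsion of the para-formyl phenoxide (opening of the dihydrofuran), and incomplete E selectivity. The fallback builds the alkene by a Heck reaction, whose syn insertion and syn β-hydride elimination give the E isomer under a weak amine base; it sets out from 16 and comes back at 18. Wittig methylenation with the much less basic ylide Ph3P=CH2 (Ph3PCH3Br, KN(SiMe3)2, THF, −78 → 0 °C) gives (2S,3S)-3-(3,5-dimethoxyphenyl)-5-ethenyl-2-(4-methoxyphenyl)-2,3-dihydro-1-benzofuran F11. Heck coupling of F11 with commercial 1-iodo-3,5-dimethoxybenzene (Pd(OAc)2, P(o-tol)3, Et3N, DMF, 90 °C) gives 18.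

Step 2. The most likely failures are incomplete exchange of catechol for the tertiary diol 2, hydrolysis of the catechol ester during handling, and some addition of boron to the internal alkyne carbon. The fallback goes through isolated intermediates; it sets out from 3 and comes back at 6. Hydroboration of 3 with pinacolborane (Cp2ZrHCl 5 mol %, Et3N, 60 °C) gives 2-[(E)-2-(3,5-dimethoxyphenyl)ethenyl]-4,4,5,5-tetramethyl-1,3,2-dioxaborolane F12. Oxidative removal of pinacol (NaIO4, NH4OAc, acetone/H2O) gives [(E)-2-(3,5-dimethoxyphenyl)ethenyl]boronic acid F13. Condensation of F13 with 2 (MgSO4, CH2Cl2, rt) gives 6.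

## Further compounds

F1 | step 4 | 1,3-dimethoxy-5-[(4-methoxyphenyl)ethynyl]benzene | COc1ccc(C#Cc2cc(OC)cc(OC)c2)cc1
F2 | step 4 | 2-(3,5-dimethoxyphenyl)-1-(4-methoxyphenyl)ethan-1-one | COc1ccc(C(=O)Cc2cc(OC)cc(OC)c2)cc1
F3 | step 4 | methyl 3-(3,5-dimethoxyphenyl)-2-(4-methoxyphenyl)-1-benzofuran-5-carboxylate | COC(=O)c1ccc2oc(-c3ccc(OC)cc3)c(-c3cc(OC)cc(OC)c3)c2c1
F4 | step 4 | racemic trans methyl 3-(3,5-dimethoxyphenyl)-2-(4-methoxyphenyl)-2,3-dihydro-1-benzofuran-5-carboxylate, 1:1 mixture of (2S,3S) and (2R,3R) | COc1ccc([C@H]2Oc3ccc(C(=O)OC)cc3[C@@H]2c2cc(OC)cc(OC)c2)cc1.COc1ccc([C@@H]2Oc3ccc(C(=O)OC)cc3[C@H]2c2cc(OC)cc(OC)c2)cc1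
F5 | step 10 | (2S,3S)-3-(3,5-dihydroxyphenyl)-2-(4-hydroxyphenyl)-2,3-dihydro-1-benzofuran-5-carbaldehyde | Oc1ccc([C@H]2Oc3ccc(C=O)cc3[C@@H]2c2cc(O)cc(O)c2)cc1
F6 | step 10 | (2S,3S)-3-[3,5-bis(tert-butyldimethylsilyloxy)phenyl]-2-[4-(tert-butyldimethylsilyloxy)phenyl]-2,3-dihydro-1-benzofuran-5-carbaldehyde | CC(C)(C)[Si](C)(C)Oc1ccc([C@H]2Oc3ccc(C=O)cc3[C@@H]2c2cc(O[Si](C)(C)C(C)(C)C)cc(O[Si](C)(C)C(C)(C)C)c2)cc1
F7 | step 10 | [3,5-bis(tert-butyldimethylsilyloxy)phenyl]methanol | CC(C)(C)[Si](C)(C)Oc1cc(CO)cc(O[Si](C)(C)C(C)(C)C)c1
F8 | step 10 | 1-(bromomethyl)-3,5-bis(tert-butyldimethylsilyloxy)benzene | CC(C)(C)[Si](C)(C)Oc1cc(CBr)cc(O[Si](C)(C)C(C)(C)C)c1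
F9 | step 10 | diethyl [3,5-bis(tert-butyldimethylsilyloxy)benzyl]phosphonate | CCOP(=O)(Cc1cc(O[Si](C)(C)C(C)(C)C)cc(O[Si](C)(C)C(C)(C)C)c1)OCC
F10 | step 10 | pentakis(tert-butyldimethylsilyl) ether of (2S,3S)-trans-δ-viniferin | CC(C)(C)[Si](C)(C)Oc1ccc([C@H]2Oc3ccc(/C=C/c4cc(O[Si](C)(C)C(C)(C)C)cc(O[Si](C)(C)C(C)(C)C)c4)cc3[C@@H]2c2cc(O[Si](C)(C)C(C)(C)C)cc(O[Si](C)(C)C(C)(C)C)c2)cc1
F11 | step 9 | (2S,3S)-3-(3,5-dimethoxyphenyl)-5-ethenyl-2-(4-methoxyphenyl)-2,3-dihydro-1-benzofuran | COc1ccc([C@H]2Oc3ccc(C=C)cc3[C@@H]2c2cc(OC)cc(OC)c2)cc1
F12 | step 2 | 2-[(E)-2-(3,5-dimethoxyphenyl)ethenyl]-4,4,5,5-tetramethyl-1,3,2-dioxaborolane | COc1cc(/C=C/B2OC(C)(C)C(C)(C)O2)cc(OC)c1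
F13 | step 2 | [(E)-2-(3,5-dimethoxyphenyl)ethenyl]boronic acid | COc1cc(/C=C/B(O)O)cc(OC)c1
A1 | alternative 1 | [(2S,3S)-3-(3,5-dimethoxyphenyl)-5-[(E)-2-(3,5-dimethoxyphenyl)ethenyl]-2-(4-methoxyphenyl)-2,3-dihydro-1-benzofuran-7-yl]trimethylsilane | COc1ccc([C@H]2Oc3c([Si](C)(C)C)cc(/C=C/c4cc(OC)cc(OC)c4)cc3[C@@H]2c2cc(OC)cc(OC)c2)cc1
A2 | alternative 1 | (3R,4S)-3-(3,5-dimethoxyphenyl)-4-(4-methoxyphenyl)-4-[(trimethylsilyl)ethynyloxy]but-1-yne | C[Si](C)(C)C#CO[C@H](c1ccc(OC)cc1)[C@H](C#C)c1cc(OC)cc(OC)c1
A3 | alternative 1 | 1-[(E)-but-1-en-3-yn-1-yl]-3,5-dimethoxybenzene | C#C/C=C/c1cc(OC)cc(OC)c1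
A4 | alternative 2 | (2S,3S)-trans-5-bromo-4-chloro-3-(3,5-dimethoxyphenyl)-2-[4-(trifluoromethylsulfonyloxy)phenyl]-2,3-dihydrobenzofuran | O=S(=O)(Oc1ccc([C@H]2Oc3ccc(Br)c(Cl)c3[C@@H]2c2cc(OC)cc(OC)c2)cc1)C(F)(F)F
A5 | alternative 2 | (2R,3R)-2-(3,5-dimethoxyphenyl)-3-[4-(trifluoromethylsulfonyloxy)phenyl]oxirane (trans) | O=S(=O)(Oc1ccc([C@H]2O[C@@H]2c2cc(OC)cc(OC)c2)cc1)C(F)(F)F
A6 | alternative 2 | 4-bromo-3-chloro-2-(trimethylsilyl)phenyl trifluoromethanesulfonate | C[Si](C)(C)c1c(OS(=O)(=O)C(F)(F)F)ccc(Br)c1Cl
A7 | alternative 3 | (2S,3S)-trans-5-bromo-3-(3,5-dimethoxyphenyl)-2-(4-methoxyphenyl)-2,3-dihydrobenzofuran | COc1ccc([C@H]2Oc3ccc(Br)cc3[C@@H]2c2cc(OC)cc(OC)c2)cc1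
A8 | alternative 3 | 4-bromo-2-[(3,5-dimethoxyphenyl)(4-methylbenzenesulfonyl)methyl]phenol (racemic) | Cc1ccc(S(=O)(=O)C(c2cc(OC)cc(OC)c2)c2cc(Br)ccc2O)cc1
A9 | alternative 3 | 1-(4-methoxybenzyl)-trans-2,5-dimethylthiolan-1-ium bromide (one enantiomer, drawn without stereodescriptors) | CC1CCC(C)[S+]1Cc1ccc(OC)cc1.[Br-]
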